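## Structural features

Compound 28 is a humulane-type sesquiterpenoid ester: one eleven-membered carbocycle whose only oxygen-bearing ring carbon is acylated by 4-hydroxy-3-methoxybenzoic acid, so that ring and arene are joined solely through the ester. The ring atoms are numbered C1 (bears the exocyclic methylene), C2=C3 (E, disubstituted), C4 (quaternary, gem-dimethyl), C5 (ester-bearing, R), C6, C7, C8(Me)=C9 (E, trisubstituted), C10 and C11. C5 is the only stereocentre, so no two stereocentres are adjacent; it sits between the quaternary C4 and the C6 methylene and must be set by a reagent or ligand. The fragile groups are the C1(=CH2)–C2=C3 diene (acid, oxidants), the medium ring with its transannular C8=C9 alkene, the neopentylic ester and the free phenol. The free C5 alkoxide could also cleave the C4–C5 bond by a retro-vinylogous aldol reaction once a C1 carbonyl is conjugated through C2=C3. The real difficulty is closing a strained eleven-membered ring containing two E alkenes while forming the congested C4–C5 bond and fixing the C5 configuration. The key step exploits C5 as a homoallylic carbinol next to the gem-dimethyl carbon C4, which carries the E C2=C3 alkene. This array is what γ-addition of a C2-metalated 3,3-dimethylallyl unit (C2–C3–C4) to a C5 aldehyde leaves behind, so one bond formation can deliver the ring, the quaternary carbon, the alkene and the stereocentre.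

## Logic of the disconnections

28 is cut at the phenolic O–Si bond to give 27. The phenol has to be masked during acylation and methylenation, and fluoride removes an aryl silyl ether without touching diene or ester. The forward step must be buffered so that the phenoxide formed does not attack the ester.

27 is cut at the exocyclic C1=CH2 bond to give ketone 26. This replaces the acid-sensitive diene by an enone that can be carried as a ketal. The ylide must add to C1 faster than it attacks the aryl ester; no free C5 alkoxide is present at this stage, so C4–C5 fragmentation is excluded.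

26 is cut at the C1 carbonyl to give dioxolane 25. The C1 oxygen has to be an sp3 ketal during ring closure. The hydrolysis must be mild enough to spare the aryl silyl ether and the ester.

25 is cut at the acyl C–O bond to give alcohol 20 and acid 23 (activated as 24); 23 is cut at its two O–Si bonds back to 21. Acylation is placed directly after ring closure, while C1 is still a ketal, so the hindered neopentylic hydroxyl can be forced without a carbonyl in the ring and is never a free alkoxide next to an enone. The demand is acylation of a hindered secondary alcohol, met with an acid chloride and a nucleophilic catalyst.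

20 is cut at C4–C5 to give the open-chain chloro aldehyde 18, via allylchromium 19. This removes the ring, the quaternary–carbinol junction, the E C2=C3 alkene and the stereocentre in one operation and leaves an achiral chain. The forward step must give γ- over α-attack, E geometry, cyclisation over oligomerisation and ligand-controlled facial selectivity.

18 is cut at C4–Cl to give tertiary alcohol 17, 17 is taken back to ester 16 (C5 oxidation level), and 16 to silyl ether 15 (O–Si). The labile allylic chloride is made last, in the presence of the finished aldehyde, and used without purification. This ordering avoids exposing a tertiary allylic chloride to hydride reagents and fluoride. The demands are partial reduction of an ester beside a free hydroxyl and chlorination without ketal loss.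

15 is cut at the two ketal C–O bonds to give enone 14. Ketalisation is safe here because C4 is quaternary, so the alkene cannot migrate. Acid-free, low-temperature conditions are needed to spare the tertiary allylic silyl ether.

14 is cut at C2=C3 (through aldol 12 and mesylate 13) to give methyl ketone 7 and aldehyde 10. The cut separates the C4 gem-dimethyl carbinol unit from the chain at a bond that a crossed aldol condensation with a non-enolisable aldehyde forms E-selectively. The demand is kinetic enolisation of 7 on the methyl side (enolate 11) beside a methyl ester.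

10 is cut back through ester 9 to hydroxy ester 8 (O–Si, then the oxidation level of the carbonyl carbon). A triethylsilyl group is chosen because it survives enolate, mesylation and ketalisation conditions yet leaves the tertiary oxygen under cold fluoride without harming the methyl ester.

7 is cut by decarboxylation to 6, and 6 at C6–C7 to allylic bromide 3 and 4 (as anion 5). A lithium ester enolate would add to the unprotected methyl ketone of 3, so a soft stabilised carbanion is used and one ester carbon is then removed. 3 is taken back through alcohol 2 to 1, where allylic oxidation of the E methyl group sets the C8=C9 geometry. The demands are SN2 (not SN2′) alkylation, mono-alkylation and retention of alkene geometry.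

## Other disconnections considered

Alternative 1: the cut is C6–C7. The thirteen-membered allyl β-keto lactone A1 would be treated with Pd(PPh3)4: zerovalent palladium ionises the allylic C7–O bond, CO2 is lost, and the C6 enolate recombines with C7 of the π-allyl to contract the ring to ketone A2.
- In its favour: the diene and the C1 methylene are carried through, so no ketal and no late methylenation are needed, which is better than the chosen plan. The first ring closure is a lactonisation and the C–C bond forms within an ion pair, so neither high dilution nor stoichiometric chromium is required, also better. The enolate is regiodefined because C4 is quaternary, which is equal.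
- Against it: the π-allyl has two termini, and attack at C9 would contract the ring to nine members. Syn/anti equilibration of the π-allyl can erode the E geometry at C8=C9, which the chosen plan fixes in its first step. Zerovalent palladium can also engage the 1,3-diene.
- Comparison: C5 emerges as a ketone, so an enantioselective reduction and the acylation would still follow. That reduction (tert-alkyl against methylene) is probably more predictable than ligand control inside a macrocyclic transition state, a point on which this alternative is the better. The steps saved at the end are spent on the reduction and on assembling A1, so step economy is about equal.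

Alternative 2: the cut is the C10–C11 bond, formed while C2–C8 breaks. The potassium alkoxide of the trans-divinylcycloheptanol A3 (KH, 18-crown-6) would undergo an anionic oxy-Cope rearrangement to the eleven-membered enolate, protonated to ketone A4.
- In its favour: the ring arises by a [3,3] ring expansion, with no entropic penalty and no dilution. The chair transition state of the trans-divinyl array delivers E C8=C9, which is equal to the chosen plan. The C5 stereocentre is installed on a seven-membered ring before expansion, which is better.
- Against it: A4 has its carbonyl at C2 and saturated C1 and C3. The C1 methylene and the C2=C3 alkene would have to be introduced afterwards with regiocontrol between two α-methylenes. A3 has two adjacent fully substituted carbons with trans vinyl groups and is itself hard to assemble.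
- Comparison: mechanistically cleaner for ring formation, but clearly worse in step economy and in the fit between the product of the key step and the target.

Alternative 3: the cut is C2=C3, bridged by sulfur. The twelve-membered sulfone A5 would be halogenated in situ at allylic C2 (KOH on Al2O3, CBr2F2, t-BuOH), deprotonated at C3, closed to the episulfone and stripped of SO2 in a Ramberg–Bäcklund contraction to the silyl ether A6.
- In its favour: the diene is formed directly with the methylene in place. The stereocentre is set in an open-chain precursor before ring closure, which is better. Ring closure at sulfur by double alkylation is usually easy, equal or better. No chromium is used.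
- Against it: alkene geometry is decided at episulfone closure, without a cyclic transition state ordering the substituents, so E at C2=C3 between two fully substituted carbons is not secured. The doubly activated C2–H invites base-mediated migration of the exocyclic alkene into conjugation with the sulfone. Deprotonation at the neopentylic C3 is slow. CBr2F2 is an ozone-depleting reagent.
- Comparison: step economy is about equal; the chosen plan is stronger on geometry control and weaker on the security of the stereocentre.

Key step: step 13

Assumption: the (S)-configured oxazoline–sulfonamide ligand is taken to steer C4 onto the Si face of the C5 aldehyde (the face that gives R); if the sense proved opposite, its mirror-image form would be used with no other change.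

## Steps

Step 1
Reactants: 1 6-methylhept-5-en-2-one
Product: 2 (5E)-7-hydroxy-6-methylhept-5-en-2-one
Conditions: SeO2 (cat.), t-BuOOH, salicylic acid (cat.), CH2Cl2, rt
Reagents that add atoms: tert-butyl hydroperoxide CC(C)(C)OO (terminal oxygen source; the oxygen is relayed by selenium dioxide O=[Se]=O)
Why: Catalytic SeO2 allylic oxidation (ene reaction, then [2,3]-sigmatropic shift) hydroxylates the methyl group trans to the chain at the more substituted alkene terminus, which fixes the E geometry of the future C8=C9 bond; the mild catalytic variant should leave the methyl ketone alone.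

Step 2
Reactants: 2 (5E)-7-hydroxy-6-methylhept-5-en-2-one
Product: 3 (5E)-7-bromo-6-methylhept-5-en-2-one
Conditions: CBr4, PPh3, CH2Cl2, 0 °C
Reagents that add atoms: tetrabromomethane BrC(Br)(Br)Br
Why: Appel bromination of a primary allylic alcohol proceeds by SN2 displacement of the oxyphosphonium ion under neutral conditions, so neither the alkene geometry nor the ketone should be affected.

Step 3
Reactants: 3 (5E)-7-bromo-6-methylhept-5-en-2-one; 4 dimethyl propanedioate (dimethyl malonate)
Product: 6 dimethyl 2-[(2E)-2-methyl-6-oxohept-2-en-1-yl]propanedioate, via sodium dimethyl malonate 5 (not isolated)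
Conditions: 4 (excess), NaH, THF, 0 °C; then 3, 0 °C to rt
Reagents that add atoms: none
Why: Malonic ester alkylation by SN2 attack at the primary allylic carbon; the stabilised anion does not add to the free methyl ketone, which a lithium ester enolate would attack, and the excess of 4 suppresses dialkylation.

Step 4
Reactants: 6 dimethyl 2-[(2E)-2-methyl-6-oxohept-2-en-1-yl]propanedioate
Product: 7 methyl (4E)-4-methyl-8-oxonon-4-enoate
Conditions: NaCl, H2O, DMSO, 150 °C
Reagents that add atoms: none
Why: Krapcho dealkoxycarbonylation (chloride demethylates one ester, the carboxylate loses CO2) leaves the C5–C6–C7 propanoate arm under neutral conditions that the ketone and the trisubstituted alkene tolerate.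

Step 5
Reactants: 8 ethyl 2-hydroxy-2-methylpropanoate
Product: 9 ethyl 2-methyl-2-[(triethylsilyl)oxy]propanoate
Conditions: Et3SiOTf, 2,6-lutidine, CH2Cl2, 0 °C
Reagents that add atoms: triethylsilyl trifluoromethanesulfonate CC[Si](CC)(CC)OS(=O)(=O)C(F)(F)F
Why: Silyl triflate with a hindered pyridine base is the standard way to silylate a tertiary alcohol; the triethylsilyl ether is stable to the later enolate, mesylation and ketalisation steps but is cleaved by cold fluoride.

Step 6
Reactants: 9 ethyl 2-methyl-2-[(triethylsilyl)oxy]propanoate
Product: 10 2-methyl-2-[(triethylsilyl)oxy]propanal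
Conditions: i-Bu2AlH, CH2Cl2, −78 °C
Reagents that add atoms: none
Why: Partial reduction of an α-oxygenated ester with i-Bu2AlH stops at the chelate-stabilised aluminium hemiacetal, which releases the non-enolisable aldehyde on work-up.

Step 7
Reactants: 7 methyl (4E)-4-methyl-8-oxonon-4-enoate; 10 2-methyl-2-[(triethylsilyl)oxy]propanal
Product: 12 methyl (4E)-10-hydroxy-4,11-dimethyl-8-oxo-11-[(triethylsilyl)oxy]dodec-4-enoate (racemic at the carbinol), via lithium enolate 11 (not isolated)
Conditions: LiN(i-Pr)2, THF, −78 °C; then 10, −78 °C
Reagents that add atoms: none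
Why: Directed aldol addition: kinetic deprotonation takes the ketone methyl group in preference to the ketone methylene and the less acidic ester α-position, and the non-enolisable aldehyde can only act as acceptor, which forms the C2–C3 bond; the new carbinol centre is removed in the next step, so its configuration is irrelevant.

Step 8
Reactants: 12 methyl (4E)-10-hydroxy-4,11-dimethyl-8-oxo-11-[(triethylsilyl)oxy]dodec-4-enoate
Product: 14 methyl (4E,9E)-4,11-dimethyl-8-oxo-11-[(triethylsilyl)oxy]dodeca-4,9-dienoate, via β-mesyloxy ketone 13 (not isolated)
Conditions: MeSO2Cl, Et3N, CH2Cl2, 0 °C; then DBU, rt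
Reagents that add atoms: none
Why: Mesylation through the sulfene pathway tolerates the hindered carbinol, and E1cB elimination of the β-mesyloxy ketone gives the conjugated enone, with E geometry favoured thermodynamically beside the quaternary carbon.

Step 9
Reactants: 14 methyl (4E,9E)-4,11-dimethyl-8-oxo-11-[(triethylsilyl)oxy]dodeca-4,9-dienoate
Product: 15 methyl (4E)-4-methyl-7-(2-{(1E)-3-methyl-3-[(triethylsilyl)oxy]but-1-en-1-yl}-1,3-dioxolan-2-yl)hept-4-enoate
Conditions: Me3SiOCH2CH2OSiMe3, Me3SiOTf (cat.), CH2Cl2, −78 to −20 °C; pyridine quench
Reagents that add atoms: 1,2-bis(trimethylsilyloxy)ethane C[Si](C)(C)OCCO[Si](C)(C)C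
Why: Noyori ketalisation works under aprotic conditions at low temperature, driven by formation of hexamethyldisiloxane, so the tertiary allylic silyl ether should survive; the alkene cannot migrate because C4 is quaternary.

Step 10
Reactants: 15 methyl (4E)-4-methyl-7-(2-{(1E)-3-methyl-3-[(triethylsilyl)oxy]but-1-en-1-yl}-1,3-dioxolan-2-yl)hept-4-enoate
Product: 16 methyl (4E)-7-{2-[(1E)-3-hydroxy-3-methylbut-1-en-1-yl]-1,3-dioxolan-2-yl}-4-methylhept-4-enoate
Conditions: Bu4NF, THF, 0 °C
Reagents that add atoms: none
Why: Fluoride cleaves the triethylsilyl ether quickly at 0 °C, conditions under which the ketal is inert and the methyl ester should not be hydrolysed.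

Step 11
Reactants: 16 methyl (4E)-7-{2-[(1E)-3-hydroxy-3-methylbut-1-en-1-yl]-1,3-dioxolan-2-yl}-4-methylhept-4-enoate
Product: 17 (4E)-7-{2-[(1E)-3-hydroxy-3-methylbut-1-en-1-yl]-1,3-dioxolan-2-yl}-4-methylhept-4-enal
Conditions: i-Bu2AlH (2.2 equiv), CH2Cl2, −78 °C; MeOH, then aq. potassium sodium tartrate
Reagents that add atoms: none
Why: The first equivalent of hydride converts the tertiary hydroxyl into its aluminium alkoxide and the second reduces the methyl ester to the aluminium hemiacetal, which is stable at −78 °C and gives the aldehyde on quench; the C5 aldehyde is thus in place before the labile halide is made.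

Step 12
Reactants: 17 (4E)-7-{2-[(1E)-3-hydroxy-3-methylbut-1-en-1-yl]-1,3-dioxolan-2-yl}-4-methylhept-4-enal
Product: 18 (4E)-7-{2-[(1E)-3-chloro-3-methylbut-1-en-1-yl]-1,3-dioxolan-2-yl}-4-methylhept-4-enal
Conditions: SOCl2, pyridine, Et2O, −30 to 0 °C; salts filtered off, crude used at once
Reagents that add atoms: thionyl chloride O=S(Cl)Cl
Why: Chlorination of a tertiary allylic alcohol through its chlorosulfite, with ion-pair collapse, under pyridine buffering that protects the ketal; any allylically transposed C2 chloride formed by ion-pair return is tolerable because it leads to the same allylchromium, so the material is not purified.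

Step 13
Reactants: 18 (4E)-7-{2-[(1E)-3-chloro-3-methylbut-1-en-1-yl]-1,3-dioxolan-2-yl}-4-methylhept-4-enal
Product: 20 (6E,9R,12E)-8,8,12-trimethyl-1,4-dioxaspiro[4.10]pentadeca-6,12-dien-9-ol, via C2-bound allylchromium 19 (not isolated)
Conditions: CrCl2, N-{2-[(4S)-4-isopropyl-4,5-dihydro-1,3-oxazol-2-yl]-6-methylphenyl}methanesulfonamide, Et3N, THF, rt; 18 added by syringe pump over 12 h (final 2 mM)
Reagents that add atoms: none
Why: Two one-electron transfers from ligand-bound divalent chromium convert the C–Cl bond of 18 into allylchromium 19, in which trivalent chromium sits on the secondary terminus C2 and not on the tertiary C4, wherever the halide originally was. 19 then adds to the tethered aldehyde through a six-membered Zimmerman–Traxler chair (Cr–O=C5···C4=C3–C2), so that C4 bonds to C5 and the double bond moves to C2=C3. The closest known reaction type is the Nozaki–Hiyama–Kishi allylation, used intramolecularly to close ten- to fourteen-membered carbocycles and known to transfer 3,3-dimethylallyl groups through their γ-carbon. The eleven-membered ring closes as an 11-exo-trig carbonyl addition in which the seven-atom tether C1–C11–C10–C9–C8–C7–C6 spans the two equatorial positions of the chair. The substrate has no stereocentre, so the R configuration at C5 (attack on the Si face of the aldehyde) must come from the chiral oxazoline–sulfonamide ligand on chromium. γ- over α-attack is secured by the position of the metal at C2 and by the nine-membered ring that α-attack would require. E geometry at C2=C3 follows from the equatorial C1 substituent on the metal-bearing carbon. Slow addition at high dilution favours cyclisation over oligomerisation, and the C1 ketal keeps the nucleophile a simple allyl system, not a dienolate or pentadienyl one.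

Step 14
Reactants: 21 4-hydroxy-3-methoxybenzoic acid (vanillic acid)
Product: 23 4-[(tert-butyldimethylsilyl)oxy]-3-methoxybenzoic acid, via bis-silyl derivative 22 (not isolated)
Conditions: t-BuMe2SiCl (2.5 equiv), imidazole, DMF, rt; then AcOH, THF/H2O, rt
Reagents that add atoms: tert-butyl(chloro)dimethylsilane CC(C)(C)[Si](C)(C)Cl
Why: Exhaustive silylation followed by selective hydrolysis of the much more labile silyl ester leaves the aryl silyl ether and frees the carboxylic acid.

Step 15
Reactants: 20 (6E,9R,12E)-8,8,12-trimethyl-1,4-dioxaspiro[4.10]pentadeca-6,12-dien-9-ol; 23 4-[(tert-butyldimethylsilyl)oxy]-3-methoxybenzoic acid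
Product: 25 (6E,9R,12E)-8,8,12-trimethyl-1,4-dioxaspiro[4.10]pentadeca-6,12-dien-9-yl 4-[(tert-butyldimethylsilyl)oxy]-3-methoxybenzoate, via acid chloride 24 (not isolated)
Conditions: 23, (COCl)2, DMF (cat.), CH2Cl2, 0 °C to rt, evaporate; then 20, Et3N, 4-(dimethylamino)pyridine, CH2Cl2, rt
Reagents that add atoms: none
Why: Acylation of a hindered secondary alcohol with an aroyl chloride under nucleophilic catalysis; the C5–O bond is not touched, so the R configuration is retained, and the ketal and alkenes are inert to the buffered conditions.

Step 16
Reactants: 25 (6E,9R,12E)-8,8,12-trimethyl-1,4-dioxaspiro[4.10]pentadeca-6,12-dien-9-yl 4-[(tert-butyldimethylsilyl)oxy]-3-methoxybenzoate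
Product: 26 (1R,3E,8E)-2,2,9-trimethyl-5-oxocycloundeca-3,8-dien-1-yl 4-[(tert-butyldimethylsilyl)oxy]-3-methoxybenzoate
Conditions: pyridinium p-toluenesulfonate, acetone/H2O, 40 °C
Reagents that add atoms: water O
Why: The allylic ketal ionises readily to a conjugated oxocarbenium ion and is hydrolysed by a weak acid that should spare the aryl silyl ether, the ester and the remote trisubstituted alkene; the C5 oxygen is already acylated, so no hydroxy enone prone to C4–C5 fragmentation is formed.

Step 17
Reactants: 26 (1R,3E,8E)-2,2,9-trimethyl-5-oxocycloundeca-3,8-dien-1-yl 4-[(tert-butyldimethylsilyl)oxy]-3-methoxybenzoate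
Product: 27 (1R,3E,8E)-2,2,9-trimethyl-5-methylidenecycloundeca-3,8-dien-1-yl 4-[(tert-butyldimethylsilyl)oxy]-3-methoxybenzoate
Conditions: Ph3PCH3Br, KN(SiMe3)2, THF, 0 °C; then 26, 0 °C to rt
Reagents that add atoms: methyltriphenylphosphonium bromide C[P+](c1ccccc1)(c1ccccc1)c1ccccc1.[Br-]
Why: Wittig methylenation; the ylide adds 1,2 to the enone carbonyl because the β-carbon C3 is neopentylic, and a ketone reacts much faster than the electron-rich hindered aryl ester; C5 is not involved.

Step 18
Reactants: 27 (1R,3E,8E)-2,2,9-trimethyl-5-methylidenecycloundeca-3,8-dien-1-yl 4-[(tert-butyldimethylsilyl)oxy]-3-methoxybenzoate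
Product: 28 (1R,3E,8E)-2,2,9-trimethyl-5-methylidenecycloundeca-3,8-dien-1-yl 4-hydroxy-3-methoxybenzoate
Conditions: Bu4NF, AcOH, THF, 0 °C
Reagents that add atoms: none
Why: Fluoride cleaves the aryl silyl ether within minutes, and the acetic acid buffer protonates the phenoxide so that neither the ester nor the diene is exposed to base.

## Compound list

1 | 6-methylhept-5-en-2-one | CC(=O)CCC=C(C)C | starting material
2 | (5E)-7-hydroxy-6-methylhept-5-en-2-one | CC(=O)CC/C=C(\C)CO | intermediate
3 | (5E)-7-bromo-6-methylhept-5-en-2-one | CC(=O)CC/C=C(\C)CBr | intermediate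
4 | dimethyl propanedioate (dimethyl malonate) | COC(=O)CC(=O)OC | starting material
5 | sodium 1,3-dimethoxy-1,3-dioxopropan-2-ide (sodium dimethyl malonate) | COC(=O)[CH-]C(=O)OC.[Na+] | intermediate (not isolated)
6 | dimethyl 2-[(2E)-2-methyl-6-oxohept-2-en-1-yl]propanedioate | COC(=O)C(C/C(C)=C/CCC(C)=O)C(=O)OC | intermediate
7 | methyl (4E)-4-methyl-8-oxonon-4-enoate | COC(=O)CC/C(C)=C/CCC(C)=O | intermediate
8 | ethyl 2-hydroxy-2-methylpropanoate | CCOC(=O)C(C)(C)O | starting material
9 | ethyl 2-methyl-2-[(triethylsilyl)oxy]propanoate | CCOC(=O)C(C)(C)O[Si](CC)(CC)CC | intermediate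
10 | 2-methyl-2-[(triethylsilyl)oxy]propanal | CC[Si](CC)(CC)OC(C)(C)C=O | intermediate
11 | methyl (4E)-8-(lithiooxy)-4-methylnona-4,8-dienoate (lithium enolate of 7) | COC(=O)CC/C(C)=C/CCC(=C)O[Li] | intermediate (not isolated)
12 | methyl (4E)-10-hydroxy-4,11-dimethyl-8-oxo-11-[(triethylsilyl)oxy]dodec-4-enoate (racemic at C10) | COC(=O)CC/C(C)=C/CCC(=O)CC(O)C(C)(C)O[Si](CC)(CC)CC | intermediate
13 | methyl (4E)-10-(methanesulfonyloxy)-4,11-dimethyl-8-oxo-11-[(triethylsilyl)oxy]dodec-4-enoate (racemic at C10) | COC(=O)CC/C(C)=C/CCC(=O)CC(OS(C)(=O)=O)C(C)(C)O[Si](CC)(CC)CC | intermediate (not isolated)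
14 | methyl (4E,9E)-4,11-dimethyl-8-oxo-11-[(triethylsilyl)oxy]dodeca-4,9-dienoate | COC(=O)CC/C(C)=C/CCC(=O)/C=C/C(C)(C)O[Si](CC)(CC)CC | intermediate
15 | methyl (4E)-4-methyl-7-(2-{(1E)-3-methyl-3-[(triethylsilyl)oxy]but-1-en-1-yl}-1,3-dioxolan-2-yl)hept-4-enoate | COC(=O)CC/C(C)=C/CCC1(OCCO1)/C=C/C(C)(C)O[Si](CC)(CC)CC | intermediate
16 | methyl (4E)-7-{2-[(1E)-3-hydroxy-3-methylbut-1-en-1-yl]-1,3-dioxolan-2-yl}-4-methylhept-4-enoate | COC(=O)CC/C(C)=C/CCC1(OCCO1)/C=C/C(C)(C)O | intermediate
17 | (4E)-7-{2-[(1E)-3-hydroxy-3-methylbut-1-en-1-yl]-1,3-dioxolan-2-yl}-4-methylhept-4-enal | O=CCC/C(C)=C/CCC1(OCCO1)/C=C/C(C)(C)O | intermediate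
18 | (4E)-7-{2-[(1E)-3-chloro-3-methylbut-1-en-1-yl]-1,3-dioxolan-2-yl}-4-methylhept-4-enal | O=CCC/C(C)=C/CCC1(OCCO1)/C=C/C(C)(C)Cl | intermediate
19 | C2-bound allylchromium from 18: trivalent chromium on C2 carrying chloride and the deprotonated sulfonamide ligand (oxazoline N→Cr bond and solvent not drawn), C3=C4 double bond | O=CCC/C(C)=C/CCC1(OCCO1)C(C=C(C)C)[Cr](Cl)N(c1c(C)cccc1C1=N[C@@H](C(C)C)CO1)S(C)(=O)=O | intermediate (not isolated)
20 | (6E,9R,12E)-8,8,12-trimethyl-1,4-dioxaspiro[4.10]pentadeca-6,12-dien-9-ol | O[C@@H]1CC/C(C)=C/CCC2(OCCO2)/C=C/C1(C)C | intermediate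
21 | 4-hydroxy-3-methoxybenzoic acid (vanillic acid) | COc1cc(C(=O)O)ccc1O | starting material
22 | tert-butyldimethylsilyl 4-[(tert-butyldimethylsilyl)oxy]-3-methoxybenzoate | COc1cc(C(=O)O[Si](C)(C)C(C)(C)C)ccc1O[Si](C)(C)C(C)(C)C | intermediate (not isolated)
23 | 4-[(tert-butyldimethylsilyl)oxy]-3-methoxybenzoic acid | COc1cc(C(=O)O)ccc1O[Si](C)(C)C(C)(C)C | intermediate
24 | 4-[(tert-butyldimethylsilyl)oxy]-3-methoxybenzoyl chloride | COc1cc(C(=O)Cl)ccc1O[Si](C)(C)C(C)(C)C | intermediate (not isolated)
25 | (6E,9R,12E)-8,8,12-trimethyl-1,4-dioxaspiro[4.10]pentadeca-6,12-dien-9-yl 4-[(tert-butyldimethylsilyl)oxy]-3-methoxybenzoate | COc1cc(C(=O)O[C@@H]2CC/C(C)=C/CCC3(OCCO3)/C=C/C2(C)C)ccc1O[Si](C)(C)C(C)(C)C | intermediate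
26 | (1R,3E,8E)-2,2,9-trimethyl-5-oxocycloundeca-3,8-dien-1-yl 4-[(tert-butyldimethylsilyl)oxy]-3-methoxybenzoate | COc1cc(C(=O)O[C@@H]2CC/C(C)=C/CCC(=O)/C=C/C2(C)C)ccc1O[Si](C)(C)C(C)(C)C | intermediate
27 | (1R,3E,8E)-2,2,9-trimethyl-5-methylidenecycloundeca-3,8-dien-1-yl 4-[(tert-butyldimethylsilyl)oxy]-3-methoxybenzoate | C=C1/C=C/C(C)(C)[C@H](OC(=O)c2ccc(O[Si](C)(C)C(C)(C)C)c(OC)c2)CC/C(C)=C/CC1 | intermediate
28 | (1R,3E,8E)-2,2,9-trimethyl-5-methylidenecycloundeca-3,8-dien-1-yl 4-hydroxy-3-methoxybenzoate | C=C1/C=C/C(C)(C)[C@H](OC(=O)c2ccc(O)c(OC)c2)CC/C(C)=C/CC1 | target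

## Step count and least certain steps

Total: 18 steps. Longest linear sequence: 15 steps (1–4, 7–13, 15–18, from 1); the branches are steps 5–6 (from 8) and step 14 (from 21).

Step 13 (key step). The most likely failure is weak enantiofacial discrimination: inside the macrocyclic chair the tether, not the ligand, may decide which aldehyde face reaches C4. Secondary hazards are reductive 1,4-loss of a dioxolane oxygen from 19 and oligomerisation. Fallback, from 18 back to 20: 18 is cyclised with CrCl2 alone in THF at the same dilution, which should give racemic (6E,12E)-8,8,12-trimethyl-1,4-dioxaspiro[4.10]pentadeca-6,12-dien-9-ol F1. Oxidation with Dess–Martin periodinane (pyridine-buffered, CH2Cl2) should give (6E,12E)-8,8,12-trimethyl-1,4-dioxaspiro[4.10]pentadeca-6,12-dien-9-one F2, a β,γ-unsaturated ketone that cannot conjugate because C4 is quaternary. Corey–Bakshi–Shibata reduction with BH3·SMe2 and (S)-2-methyl-CBS-oxazaborolidine, which distinguishes the tert-alkyl C4 side from the C6 methylene, should then give the R alcohol 20.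

Step 12. The most likely failure is ionisation of the chlorosulfite with loss of a methyl proton to an isopropenyl diene, or attack of the activating agent and amine base on the unprotected aldehyde, because two sensitive groups are present together. Fallback, from 16 back to 18: the hydroxy ester 16 is chlorinated under the same conditions, where no aldehyde interferes and the product can be passed through a short pad of basic Al2O3, to give methyl (4E)-7-{2-[(1E)-3-chloro-3-methylbut-1-en-1-yl]-1,3-dioxolan-2-yl}-4-methylhept-4-enoate F3. One equivalent of i-Bu2AlH in toluene at −78 °C then reduces the ester to aldehyde 18 as the last operation.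

Step 11. The most likely failure is collapse of the aluminium hemiacetal before the quench, giving over-reduction to the primary alcohol beside unreacted ester. Fallback, from 16 back to 17: complete reduction with LiAlH4 in THF at 0 °C gives the diol (4E)-7-{2-[(1E)-3-hydroxy-3-methylbut-1-en-1-yl]-1,3-dioxolan-2-yl}-4-methylhept-4-en-1-ol F4. Oxidation with catalytic 2,2,6,6-tetramethylpiperidin-1-oxyl and PhI(OAc)2 in CH2Cl2, selective for the primary hydroxyl, leaves the tertiary allylic alcohol untouched and gives 17.

Step 17. The most likely failure is acyl transfer from the aryl ester to the nucleophilic ylide, or reversible enolisation at C11 that stalls the methylenation. Loss of the aryl silyl group alone would be harmless, since it only anticipates step 18. Fallback, from 20 back to 27: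
- The C5 hydroxyl of 20 is silylated (t-BuMe2SiOTf, 2,6-lutidine, CH2Cl2) to tert-butyldimethyl{[(6E,9R,12E)-8,8,12-trimethyl-1,4-dioxaspiro[4.10]pentadeca-6,12-dien-9-yl]oxy}silane F5.
- Pyridinium p-toluenesulfonate in aqueous acetone removes the ketal to give (2E,5R,8E)-5-[(tert-butyldimethylsilyl)oxy]-4,4,8-trimethylcycloundeca-2,8-dien-1-one F6.
- Wittig methylenation, now with no ester in the molecule, gives tert-butyldimethyl{[(1R,3E,8E)-2,2,9-trimethyl-5-methylidenecycloundeca-3,8-dien-1-yl]oxy}silane F7, identical with A6.
- Bu4NF in warm THF frees (1R,3E,8E)-2,2,9-trimethyl-5-methylidenecycloundeca-3,8-dien-1-ol F8, which is acylated with 24 (Et3N, 4-(dimethylamino)pyridine, CH2Cl2) to give 27.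

## Further compounds

F1 | step 13 | (6E,12E)-8,8,12-trimethyl-1,4-dioxaspiro[4.10]pentadeca-6,12-dien-9-ol (racemic) | OC1CC/C(C)=C/CCC2(OCCO2)/C=C/C1(C)C
F2 | step 13 | (6E,12E)-8,8,12-trimethyl-1,4-dioxaspiro[4.10]pentadeca-6,12-dien-9-one | O=C1CC/C(C)=C/CCC2(OCCO2)/C=C/C1(C)C
F3 | step 12 | methyl (4E)-7-{2-[(1E)-3-chloro-3-methylbut-1-en-1-yl]-1,3-dioxolan-2-yl}-4-methylhept-4-enoate | COC(=O)CC/C(C)=C/CCC1(OCCO1)/C=C/C(C)(C)Cl
F4 | step 11 | (4E)-7-{2-[(1E)-3-hydroxy-3-methylbut-1-en-1-yl]-1,3-dioxolan-2-yl}-4-methylhept-4-en-1-ol | OCCC/C(C)=C/CCC1(OCCO1)/C=C/C(C)(C)O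
F5 | step 17 | tert-butyldimethyl{[(6E,9R,12E)-8,8,12-trimethyl-1,4-dioxaspiro[4.10]pentadeca-6,12-dien-9-yl]oxy}silane | CC(C)(C)[Si](C)(C)O[C@@H]1CC/C(C)=C/CCC2(OCCO2)/C=C/C1(C)C
F6 | step 17 | (2E,5R,8E)-5-[(tert-butyldimethylsilyl)oxy]-4,4,8-trimethylcycloundeca-2,8-dien-1-one | CC(C)(C)[Si](C)(C)O[C@@H]1CC/C(C)=C/CCC(=O)/C=C/C1(C)C
F7 | step 17 | tert-butyldimethyl{[(1R,3E,8E)-2,2,9-trimethyl-5-methylidenecycloundeca-3,8-dien-1-yl]oxy}silane | C=C1/C=C/C(C)(C)[C@H](O[Si](C)(C)C(C)(C)C)CC/C(C)=C/CC1
F8 | step 17 | (1R,3E,8E)-2,2,9-trimethyl-5-methylidenecycloundeca-3,8-dien-1-ol | C=C1/C=C/C(C)(C)[C@H](O)CC/C(C)=C/CC1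
A1 | alternative 1 | (6E,11E)-5,5,12-trimethyl-8-methylidene-1-oxacyclotrideca-6,11-diene-2,4-dione | C=C1/C=C/C(C)(C)C(=O)CC(=O)OC/C(C)=C/CC1
A2 | alternative 1 | (3E,8E)-2,2,9-trimethyl-5-methylidenecycloundeca-3,8-dien-1-one | C=C1/C=C/C(C)(C)C(=O)CC/C(C)=C/CC1
A3 | alternative 2 | (5R)-5-[(tert-butyldimethylsilyl)oxy]-1,2-diethenyl-2,6,6-trimethylcycloheptan-1-ol, ethenyl groups trans | C=C[C@@]1(O)CC(C)(C)[C@H](O[Si](C)(C)C(C)(C)C)CC[C@]1(C)C=C
A4 | alternative 2 | (5E,9R)-9-[(tert-butyldimethylsilyl)oxy]-6,10,10-trimethylcycloundec-5-en-1-one | O=C1CCC/C=C(C)/CC[C@@H](O[Si](C)(C)C(C)(C)C)C(C)(C)C1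
A5 | alternative 3 | (6E,10R)-10-[(tert-butyldimethylsilyl)oxy]-7,11,11-trimethyl-3-methylidene-1-thiacyclododec-6-ene 1,1-dioxide | C=C1CS(=O)(=O)CC(C)(C)[C@H](O[Si](C)(C)C(C)(C)C)CC/C(C)=C/CC1
A6 | alternative 3 | tert-butyldimethyl{[(1R,3E,8E)-2,2,9-trimethyl-5-methylidenecycloundeca-3,8-dien-1-yl]oxy}silane | C=C1/C=C/C(C)(C)[C@H](O[Si](C)(C)C(C)(C)C)CC/C(C)=C/CC1
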